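## Retrosynthetic overview

- Rings A and C are both made in the last operation: the flavanone is cut to a cross-conjugated aryl enynone (B ring, C2–C4, C4a, C5) and Chan's diene (C6–C8, C8a and both phenol oxygens).
- A Diels–Alder benzannulation at the terminal ynone builds ring A as a 2',4'-dioxygenated aryl ketone. The freed 2'-OH then closes ring C by a catalyst-controlled oxa-Michael addition that sets C2 as (S).
- The enynone comes from a Weinreb enamide and ethynylmagnesium bromide; the enamide comes from the diprenyl aldehyde by HWE olefination.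
- The aldehyde comes from double Stille prenylation of 3,5-dibromo-4-methoxybenzaldehyde, itself from O-methylation of 3,5-dibromo-4-hydroxybenzaldehyde.
- Ring order: B (bought), then A, then C, with A and C formed in one pot.

Assumption: Chan's diene 10 and prenylstannane 4 are bought. The sense of induction of the cinchona thiourea in step 5 is checked by chiral HPLC on a test run; the pseudoenantiomer that gives 2S is used.

## Route

Step 1
Reactants: 1 3,5-dibromo-4-hydroxybenzaldehyde; 2 iodomethane
Product: 3 3,5-dibromo-4-methoxybenzaldehyde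
Conditions: MeI (1.5 equiv), K2CO3, DMF, rt
Reagents that add atoms: iodomethane 2, CI
Why: Williamson ether synthesis; the acidic 2,6-dibromophenoxide is methylated by SN2 on MeI and the aldehyde is inert to K2CO3.

Step 2
Reactants: 3 3,5-dibromo-4-methoxybenzaldehyde; 4 tributyl(3-methylbut-2-en-1-yl)stannane (2.4 equiv)
Product: 5 4-methoxy-3,5-bis(3-methylbut-2-en-1-yl)benzaldehyde
Conditions: Pd(PPh3)4 (5 mol%), DMF, 100 °C
Reagents that add atoms: tributyl(3-methylbut-2-en-1-yl)stannane 4, CCCC[Sn](CCCC)(CCCC)CC=C(C)C
Why: Double Stille cross-coupling; reductive elimination at the unsubstituted allyl terminus gives the linear prenyl arene, and the aldehyde tolerates the neutral conditions.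

Step 3
Reactants: 5 4-methoxy-3,5-bis(3-methylbut-2-en-1-yl)benzaldehyde; 6 diethyl {2-[methoxy(methyl)amino]-2-oxoethyl}phosphonate
Product: 7 (2E)-N-methoxy-3-[4-methoxy-3,5-bis(3-methylbut-2-en-1-yl)phenyl]-N-methylprop-2-enamide
Conditions: NaH, THF, 0 °C→rt
Reagents that add atoms: diethyl {2-[methoxy(methyl)amino]-2-oxoethyl}phosphonate 6, CCOP(=O)(CC(=O)N(C)OC)OCC
Why: Horner–Wadsworth–Emmons olefination; the stabilised phosphonate anion gives the (E)-enamide.

Step 4
Reactants: 7 (2E)-N-methoxy-3-[4-methoxy-3,5-bis(3-methylbut-2-en-1-yl)phenyl]-N-methylprop-2-enamide; 8 ethynylmagnesium bromide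
Product: 9 (1E)-1-[4-methoxy-3,5-bis(3-methylbut-2-en-1-yl)phenyl]pent-1-en-4-yn-3-one
Conditions: HC≡CMgBr (0.5 M in THF), THF, −78→0 °C; inverse quench into cold 1 M HCl
Reagents that add atoms: ethynylmagnesium bromide 8, C#C[Mg]Br
Why: Weinreb ketone synthesis; the magnesium chelate stops at mono-addition and collapses to the ynone only on the cold acidic quench, which also protonates the released amine so that it cannot add to the ynone.

Step 5
Reactants: 9 (1E)-1-[4-methoxy-3,5-bis(3-methylbut-2-en-1-yl)phenyl]pent-1-en-4-yn-3-one; 10 1-methoxy-1,3-bis(trimethylsilyloxy)buta-1,3-diene (Chan's diene, 1.3 equiv)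
Product: 14 (2S)-7-hydroxy-2-[4-methoxy-3,5-bis(3-methylbut-2-en-1-yl)phenyl]-2,3-dihydro-4H-chromen-4-one (abyssinone IV 4'-OMe ether), via Diels–Alder adduct 11 (not isolated), via bis-silyl chalcone 12 (not isolated), via dihydroxychalcone 13 (not isolated)
Conditions: 10, PhMe, 0→40 °C; then MeOH (5 equiv), 9-epi-aminoquinine or 9-epi-aminoquinidine 3,5-bis(trifluoromethyl)phenyl thiourea (15 mol%; the pseudoenantiomer that delivers 2S), PhMe, −20 °C
Reagents that add atoms: 1-methoxy-1,3-bis(trimethylsilyloxy)buta-1,3-diene 10, COC(O[Si](C)(C)C)=CC(=C)O[Si](C)(C)C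
Why: Proposed new method: the terminal ynone of 9 is its most reactive 2π unit and adds the ketene-acetal diene with the CH2 terminus on the alkyne CH (Diels–Alder benzannulation, the known behaviour of Chan- and Brassard-type dienes towards acetylenic ketones and esters), adduct 11 aromatises by loss of methanol, methanolysis of the aryl silyl ethers unmasks chalcone 13, and the bifunctional cinchona thiourea (quinuclidine as general base on the 2'-OH, thiourea hydrogen-bonded to the enone C=O) delivers the phenol oxygen to the Si face of the β-carbon in an enantioselective intramolecular oxa-Michael addition that sets C2 as (S); the closest known reactions are thiourea-catalysed oxa-Michael flavanone syntheses of ester-activated chalcones and cinchona-base cyclisations of plain 2'-hydroxychalcones, the latter with only moderate ee.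

## Compound list

1 | 3,5-dibromo-4-hydroxybenzaldehyde | O=Cc1cc(Br)c(O)c(Br)c1 | starting material
2 | iodomethane | CI | starting material
3 | 3,5-dibromo-4-methoxybenzaldehyde | COc1c(Br)cc(C=O)cc1Br | intermediate
4 | tributyl(3-methylbut-2-en-1-yl)stannane | CCCC[Sn](CCCC)(CCCC)CC=C(C)C | starting material
5 | 4-methoxy-3,5-bis(3-methylbut-2-en-1-yl)benzaldehyde | COc1c(CC=C(C)C)cc(C=O)cc1CC=C(C)C | intermediate
6 | diethyl {2-[methoxy(methyl)amino]-2-oxoethyl}phosphonate | CCOP(=O)(CC(=O)N(C)OC)OCC | starting material
7 | (2E)-N-methoxy-3-[4-methoxy-3,5-bis(3-methylbut-2-en-1-yl)phenyl]-N-methylprop-2-enamide | CON(C)C(=O)/C=C/c1cc(CC=C(C)C)c(OC)c(CC=C(C)C)c1 | intermediate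
8 | ethynylmagnesium bromide | C#C[Mg]Br | starting material
9 | (1E)-1-[4-methoxy-3,5-bis(3-methylbut-2-en-1-yl)phenyl]pent-1-en-4-yn-3-one | C#CC(=O)/C=C/c1cc(CC=C(C)C)c(OC)c(CC=C(C)C)c1 | intermediate
10 | 1-methoxy-1,3-bis(trimethylsilyloxy)buta-1,3-diene (Chan's diene) | COC(O[Si](C)(C)C)=CC(=C)O[Si](C)(C)C | starting material
11 | Diels–Alder adduct: (2E)-1-[6-methoxy-4,6-bis(trimethylsilyloxy)cyclohexa-1,4-dien-1-yl]-3-[4-methoxy-3,5-bis(3-methylbut-2-en-1-yl)phenyl]prop-2-en-1-one, racemic at the ketal carbon | COC1(O[Si](C)(C)C)C=C(O[Si](C)(C)C)CC=C1C(=O)/C=C/c1cc(CC=C(C)C)c(OC)c(CC=C(C)C)c1 | intermediate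
12 | bis-silyl chalcone: (2E)-1-[2,4-bis(trimethylsilyloxy)phenyl]-3-[4-methoxy-3,5-bis(3-methylbut-2-en-1-yl)phenyl]prop-2-en-1-one | C[Si](C)(C)Oc1ccc(C(=O)/C=C/c2cc(CC=C(C)C)c(OC)c(CC=C(C)C)c2)c(O[Si](C)(C)C)c1 | intermediate
13 | dihydroxychalcone: (2E)-1-(2,4-dihydroxyphenyl)-3-[4-methoxy-3,5-bis(3-methylbut-2-en-1-yl)phenyl]prop-2-en-1-one | O=C(/C=C/c1cc(CC=C(C)C)c(OC)c(CC=C(C)C)c1)c1ccc(O)cc1O | intermediate
14 | (2S)-7-hydroxy-2-[4-methoxy-3,5-bis(3-methylbut-2-en-1-yl)phenyl]-2,3-dihydro-4H-chromen-4-one (abyssinone IV 4'-OMe ether) | COc1c(CC=C(C)C)cc([C@@H]2CC(=O)c3ccc(O)cc3O2)cc1CC=C(C)C | target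

## Step count and risks

Total steps: 5. Longest linear sequence: 5 (1 → 3 → 5 → 7 → 9 → 14).

Steps most likely to fail:

**Step 5 (domino benzannulation and asymmetric oxa-Michael).** The most likely failure is low ee or incomplete closure of the unactivated 2',4'-dihydroxychalcone. The fallback moves stereocontrol from the small-molecule catalyst to an enzyme and uncouples the two ring closures. The Diels–Alder, aromatisation and methanolysis are run without the thiourea (MeOH with a little AcOH) and the dihydroxychalcone 13 is isolated. It is then cyclised in a separate biocatalytic step with a recombinant type II (legume) chalcone isomerase in phosphate buffer pH 7.5 with 5–10% DMSO at 25 °C. This enzyme class converts 6'-deoxychalcones into (2S)-flavanones; acceptance of the bulky diprenyl B ring is untested. The fallback sets out from 13 and comes back at 14; it makes no compound beyond the list (F0).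

**Step 2 (double Stille prenylation).** The risks are partial γ-coupling to reverse-prenyl isomers or incomplete second coupling next to the methoxy group. The fallback sets out from 3 and installs the prenyl groups in two stages. A double Stille coupling with allyltributylstannane (Pd(PPh3)4, DMF, 90 °C), which has no α/γ ambiguity, gives 3,5-diallyl-4-methoxybenzaldehyde F1. Double olefin cross-metathesis with excess 2-methylbut-2-ene (Grubbs II, CH2Cl2, 40 °C) then gives the prenyl groups, and the route is rejoined at 5.

**Step 4 (ynone from the Weinreb amide).** The risks are addition of the released N,O-dimethylhydroxylamine to the terminal ynone and loss of the sensitive enynone on isolation. The fallback sets out from 7 and reaches the ketone by 1,2-addition and oxidation instead of acyl substitution. DIBAL-H (THF, −78 °C) gives (2E)-3-[4-methoxy-3,5-bis(3-methylbut-2-en-1-yl)phenyl]prop-2-enal F2. Ethynylmagnesium bromide 8 (THF, −78 °C) gives racemic (1E)-1-[4-methoxy-3,5-bis(3-methylbut-2-en-1-yl)phenyl]pent-1-en-4-yn-3-ol F3. Oxidation with MnO2 (CH2Cl2, rt) returns to the route at 9.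

## Further compounds

F0 | step 5 | none | none
F1 | step 2 | 3,5-diallyl-4-methoxybenzaldehyde | C=CCc1cc(C=O)cc(CC=C)c1OC
F2 | step 4 | (2E)-3-[4-methoxy-3,5-bis(3-methylbut-2-en-1-yl)phenyl]prop-2-enal | O=C/C=C/c1cc(CC=C(C)C)c(OC)c(CC=C(C)C)c1
F3 | step 4 | (1E)-1-[4-methoxy-3,5-bis(3-methylbut-2-en-1-yl)phenyl]pent-1-en-4-yn-3-ol (racemic) | C#CC(O)/C=C/c1cc(CC=C(C)C)c(OC)c(CC=C(C)C)c1
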